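Labels: chromone A is the 7-hydroxy-5-(2-oxopropyl) half and chromone B the 2-isopropyl-8-methoxy half, with usual chromone numbering (kept for the monocyclic forerunners of A). One bridge CH2 joins A-C2 to B-C5.
Enabling feature: in the benzene ring of A the OH sits on C7 between unsubstituted C6 and C8, and the only carbon substituent is on C5. This is the imprint of a ketene carbon (C7), a diazo carbon (C8), a methylene terminus (C6) and a substituted alkene carbon (C5). The pyrone ring of A (bridge on C2, H on C3, C4=O, handles at C4a and C8a) has the substitution pattern of kojic acid.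
Cuts, in retrosynthetic order: side-chain ketone to dioxolane; C6-C7 and C8a-C8 (benzene ring of A opened to a 4-pyrone with a diazoacetyl group on C8a and a 1,1-disubstituted alkene on C4a); C7-C8 (acylation of a diazo carbon); C4a-C5 (Suzuki); bridge CH2 to B-C5 (Suzuki); the formaldehyde carbon on C8a, which ends as C7.
Forward order: the pyrone ring of A is bought with kojic acid. The pyrone ring of B is closed on 2',6'-dihydroxyacetophenone. The halves are joined at the bridge, the alkenyl chain goes onto C4a, and the benzene ring of A forms last, followed by ketal hydrolysis.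
Stereochemistry: the target has no stereocentre and no stereogenic double bond, so nothing has to be controlled.
Key step: step 18

Step 1
Reactants: 1 kojic acid; 2 formaldehyde
Product: 3 3-hydroxy-2,6-bis(hydroxymethyl)-4H-pyran-4-one
Conditions: NaOH (1.1 equiv), 37% aq. CH2O (1.1 equiv), H2O, rt; then HCl to pH 2
Reagents that add atoms: none
Why: Base-mediated hydroxymethylation (Lederer-Manasse type aldol addition) of the enolate of 1 can occur only at C6, the free position next to the enol oxygen, and is a known reaction of kojic acid.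

Step 2
Reactants: 3 3-hydroxy-2,6-bis(hydroxymethyl)-4H-pyran-4-one
Product: 4 6-(hydroxymethyl)-2,2-dimethyl-4H-pyrano[3,2-d][1,3]dioxin-8-one (acetonide across the enol O and the neighbouring CH2O)
Conditions: Me2C(OMe)2, TsOH·H2O (cat.), DMF, rt; Et3N quench, aqueous work-up
Reagents that add atoms: 2,2-dimethoxypropane COC(C)(C)OC
Why: Acid-catalysed transketalisation ties the enol OH and the adjacent CH2OH into a six-membered acetonide, as with salicyl alcohol and pyridoxine, while the remote CH2OH has no partner oxygen and stays free (a mixed acetal formed there should fall off on work-up).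

Step 3
Reactants: 4 6-(hydroxymethyl)-2,2-dimethyl-4H-pyrano[3,2-d][1,3]dioxin-8-one
Product: 5 6-(chloromethyl)-2,2-dimethyl-4H-pyrano[3,2-d][1,3]dioxin-8-one
Conditions: PPh3, NCS, THF, 0 °C to rt
Reagents that add atoms: N-chlorosuccinimide O=C1CCC(=O)N1Cl
Why: Appel-type chlorination through the alkoxyphosphonium salt is neutral, so the acetonide should survive, and displacement at the activated pyronylmethyl carbon is fast.

Step 4
Reactants: 6 2',6'-dihydroxyacetophenone; 7 isobutyryl chloride
Product: 10 5-hydroxy-2-isopropyl-4H-chromen-4-one, via trilithium salt 8 (not isolated), via diketone 9 (not isolated)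
Conditions: LiN(SiMe3)2 (4.2 equiv), THF, -78 to -10 °C; 7, -78 °C to rt; aq. HCl; then AcOH, H2SO4 (cat.), 95 °C
Reagents that add atoms: none
Why: Claisen-type C-acylation of the enolate carbon of the trianion (the direct variant of the Baker-Venkataraman route) gives the 1,3-diketone, acid-catalysed cyclodehydration closes the pyrone ring of B, and the two equivalent phenol groups allow only one chromone.

Step 5
Reactants: 10 5-hydroxy-2-isopropyl-4H-chromen-4-one
Product: 12 5,8-dihydroxy-2-isopropyl-4H-chromen-4-one, via aryl sulfate 11 (not isolated)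
Conditions: K2S2O8, aq. KOH, 10-20 °C; HCl, extraction of unchanged 10; then aq. HCl, 90 °C
Reagents that add atoms: potassium peroxydisulfate [K+].[K+].[O-]S(=O)(=O)OOS(=O)(=O)[O-]
Why: In the Elbs persulfate oxidation the phenoxide attacks peroxydisulfate through its para carbon C8 and acid hydrolysis of the aryl sulfate frees the hydroquinone, a conversion known for 5-hydroxychromones and 5-hydroxyflavones.

Step 6
Reactants: 12 5,8-dihydroxy-2-isopropyl-4H-chromen-4-one
Product: 13 5-hydroxy-2-isopropyl-8-methoxy-4H-chromen-4-one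
Conditions: MeI (1.05 equiv), K2CO3 (1.1 equiv), acetone, argon, 40 °C
Reagents that add atoms: iodomethane CI
Why: Williamson methylation with one equivalent of MeI should take the 8-OH only, because the 5-OH is locked in a hydrogen bond to the C4 carbonyl and is far less nucleophilic under carbonate conditions.

Step 7
Reactants: 13 5-hydroxy-2-isopropyl-8-methoxy-4H-chromen-4-one
Product: 14 2-isopropyl-8-methoxy-4-oxo-4H-chromen-5-yl trifluoromethanesulfonate
Conditions: Tf2O, pyridine, CH2Cl2, 0 °C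
Reagents that add atoms: trifluoromethanesulfonic anhydride O=S(=O)(OS(=O)(=O)C(F)(F)F)C(F)(F)F
Why: O-sulfonylation with the strong electrophile Tf2O overcomes the chelation of the 5-OH, as is standard for 5-hydroxychromones and flavones, and turns C5-O into a leaving group.

Step 8
Reactants: 14 2-isopropyl-8-methoxy-4-oxo-4H-chromen-5-yl trifluoromethanesulfonate
Product: 15 2-isopropyl-8-methoxy-5-(4,4,5,5-tetramethyl-1,3,2-dioxaborolan-2-yl)-4H-chromen-4-one
Conditions: B2pin2, PdCl2(dppf) (5 mol %), KOAc, 1,4-dioxane, 90 °C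
Reagents that add atoms: bis(pinacolato)diboron CC1(C)OB(OC1(C)C)B1OC(C)(C)C(C)(C)O1
Why: Miyaura borylation of an aryl triflate works with the weak base KOAc, which neither promotes coupling of 15 with 14 nor harms the chromone.

Step 9
Reactants: 5 6-(chloromethyl)-2,2-dimethyl-4H-pyrano[3,2-d][1,3]dioxin-8-one; 15 2-isopropyl-8-methoxy-5-(4,4,5,5-tetramethyl-1,3,2-dioxaborolan-2-yl)-4H-chromen-4-one
Product: 16 6-[(2-isopropyl-8-methoxy-4-oxo-4H-chromen-5-yl)methyl]-2,2-dimethyl-4H-pyrano[3,2-d][1,3]dioxin-8-one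
Conditions: PdCl2(dppf) (5 mol %), K3PO4, THF/H2O (10:1), 60 °C
Reagents that add atoms: none
Why: Suzuki-Miyaura coupling of a heterobenzylic chloride with an arylboronate forms the bond from the bridge CH2 to B-C5, since oxidative addition into the activated C-Cl bond is easy, no beta-hydrogen is present and the acetonide masks the metal-chelating hydroxypyrone.

Step 10
Reactants: 16 6-[(2-isopropyl-8-methoxy-4-oxo-4H-chromen-5-yl)methyl]-2,2-dimethyl-4H-pyrano[3,2-d][1,3]dioxin-8-one
Product: 17 5-{[5-hydroxy-6-(hydroxymethyl)-4-oxo-4H-pyran-2-yl]methyl}-2-isopropyl-8-methoxy-4H-chromen-4-one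
Conditions: 1 M HCl, THF, rt
Reagents that add atoms: none
Why: Acid-catalysed acetonide hydrolysis frees the enol OH and the CH2OH, while pyrone, chromone and aryl methyl ether are inert to dilute acid.

Step 11
Reactants: 17 5-{[5-hydroxy-6-(hydroxymethyl)-4-oxo-4H-pyran-2-yl]methyl}-2-isopropyl-8-methoxy-4H-chromen-4-one
Product: 18 2-(hydroxymethyl)-6-[(2-isopropyl-8-methoxy-4-oxo-4H-chromen-5-yl)methyl]-4-oxo-4H-pyran-3-yl trifluoromethanesulfonate
Conditions: PhNTf2 (1.05 equiv), Et3N, CH2Cl2, 0 °C to rt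
Reagents that add atoms: N-phenylbis(trifluoromethanesulfonimide) O=S(=O)(N(c1ccccc1)S(=O)(=O)C(F)(F)F)C(F)(F)F
Why: Chemoselective phenol-type triflation is expected because Et3N ionises only the acidic enol OH and the mild triflyl donor PhNTf2 reacts with that oxyanion but not with the neutral primary alcohol.

Step 12
Reactants: 19 acetylacetone
Product: 20 1-(2-methyl-1,3-dioxolan-2-yl)propan-2-one
Conditions: HOCH2CH2OH (1.0 equiv), TsOH·H2O (cat.), toluene, reflux with azeotropic removal of water; distillation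
Reagents that add atoms: ethylene glycol OCCO
Why: Acid-catalysed ketalisation with one equivalent of diol gives the known monoketal, which distillation separates from diketone and bisketal.

Step 13
Reactants: 20 1-(2-methyl-1,3-dioxolan-2-yl)propan-2-one
Product: 22 3-(2-methyl-1,3-dioxolan-2-yl)prop-1-en-2-yl trifluoromethanesulfonate, via lithium enolate 21 (not isolated)
Conditions: LiN(iPr)2 (1.05 equiv), THF, -78 °C; PhNTf2, -78 to 0 °C
Reagents that add atoms: N-phenylbis(trifluoromethanesulfonimide) O=S(=O)(N(c1ccccc1)S(=O)(=O)C(F)(F)F)C(F)(F)F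
Why: Kinetic deprotonation takes the unhindered methyl protons rather than the neopentyl-like CH2 next to the ketal, and O-triflation of the terminal enolate is the standard enol triflate synthesis of 1-alken-2-yl triflates.

Step 14
Reactants: 22 3-(2-methyl-1,3-dioxolan-2-yl)prop-1-en-2-yl trifluoromethanesulfonate
Product: 23 4,4,5,5-tetramethyl-2-[3-(2-methyl-1,3-dioxolan-2-yl)prop-1-en-2-yl]-1,3,2-dioxaborolane
Conditions: B2pin2, PdCl2(PPh3)2 (3 mol %), PPh3, KOPh, toluene, 50 °C
Reagents that add atoms: bis(pinacolato)diboron CC1(C)OB(OC1(C)C)B1OC(C)(C)C(C)(C)O1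
Why: Miyaura borylation of alkenyl triflates with KOPh as base is established for 1-alken-2-yl triflates and keeps the double bond where the triflate fixed it.

Step 15
Reactants: 18 2-(hydroxymethyl)-6-[(2-isopropyl-8-methoxy-4-oxo-4H-chromen-5-yl)methyl]-4-oxo-4H-pyran-3-yl trifluoromethanesulfonate; 23 4,4,5,5-tetramethyl-2-[3-(2-methyl-1,3-dioxolan-2-yl)prop-1-en-2-yl]-1,3,2-dioxaborolane
Product: 24 5-({6-(hydroxymethyl)-5-[3-(2-methyl-1,3-dioxolan-2-yl)prop-1-en-2-yl]-4-oxo-4H-pyran-2-yl}methyl)-2-isopropyl-8-methoxy-4H-chromen-4-one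
Conditions: Pd(OAc)2 (5 mol %), SPhos (10 mol %), K3PO4, THF/H2O (10:1), 50 °C
Reagents that add atoms: none
Why: Suzuki-Miyaura coupling of 3-triflyloxy-4-pyrones is known for kojic acid and maltol triflates and forms C4a-C5 here, the electron-poor C-OTf bond adding quickly to palladium and the bulky electron-rich SPhos easing transmetalation at the crowded centre.

Step 16
Reactants: 24 5-({6-(hydroxymethyl)-5-[3-(2-methyl-1,3-dioxolan-2-yl)prop-1-en-2-yl]-4-oxo-4H-pyran-2-yl}methyl)-2-isopropyl-8-methoxy-4H-chromen-4-one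
Product: 26 6-[(2-isopropyl-8-methoxy-4-oxo-4H-chromen-5-yl)methyl]-3-[3-(2-methyl-1,3-dioxolan-2-yl)prop-1-en-2-yl]-4-oxo-4H-pyran-2-carboxylic acid, via aldehyde 25 (not isolated)
Conditions: TEMPO (0.2 equiv), PhI(OAc)2 (2.5 equiv), MeCN/aq. phosphate buffer pH 7, rt; extraction at pH 3, 0 °C
Reagents that add atoms: water O
Why: Oxoammonium (TEMPO/PhI(OAc)2) oxidation carries a primary alcohol through the aldehyde hydrate to the acid in one flask, spares the alkene and the bridge CH2, keeps the dienal from accumulating, and the buffer protects the dioxolane from the acetic acid formed.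

Step 17
Reactants: 26 6-[(2-isopropyl-8-methoxy-4-oxo-4H-chromen-5-yl)methyl]-3-[3-(2-methyl-1,3-dioxolan-2-yl)prop-1-en-2-yl]-4-oxo-4H-pyran-2-carboxylic acid; 27 (trimethylsilyl)diazomethane
Product: 29 5-({6-(diazoacetyl)-5-[3-(2-methyl-1,3-dioxolan-2-yl)prop-1-en-2-yl]-4-oxo-4H-pyran-2-yl}methyl)-2-isopropyl-8-methoxy-4H-chromen-4-one, via acid chloride 28 (not isolated)
Conditions: Me2C=C(Cl)NMe2 (1.2 equiv), CH2Cl2, 0 °C to rt; then 27 (2.2 equiv), THF/MeCN, 0 °C; aq. NaHCO3; product kept cold and dark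
Reagents that add atoms: none
Why: This is the first stage of the Arndt-Eistert sequence, in which the neutral alpha-chloroenamine makes the acid chloride without HCl (safe for the ketal) and C-acylation of 27 with loss of Me3SiCl forms bond C7-C8 of the diazoketone.

Step 18
Reactants: 29 5-({6-(diazoacetyl)-5-[3-(2-methyl-1,3-dioxolan-2-yl)prop-1-en-2-yl]-4-oxo-4H-pyran-2-yl}methyl)-2-isopropyl-8-methoxy-4H-chromen-4-one
Product: 32 7-hydroxy-2-[(2-isopropyl-8-methoxy-4-oxo-4H-chromen-5-yl)methyl]-5-[(2-methyl-1,3-dioxolan-2-yl)methyl]-4H-chromen-4-one, via dienylketene 30 (not isolated), via cyclohexadienone 31 (not isolated)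
Conditions: hν (LED, 420-450 nm), dry degassed toluene (5 mM), 20 °C; then 60 °C in the dark
Reagents that add atoms: none
Why: Proposed new method: light absorbed by the diazoketone in its s-Z conformer expels N2 while pyrone carbon C8a shifts from the carbonyl carbon to the diazo carbon (Wolff rearrangement, new bond C8a-C8), so ketene 30 arises with C7=C8, C8a=C4a and C5=C6 as a hexatriene whose central double bond is endocyclic and whose termini C6 and C7 therefore cannot turn away from each other. The closest known reaction type is the photochemical Wolff rearrangement of unsaturated diazoketones coupled to the electrocyclisation of a dienylketene to a phenol, the closing stage of vinylketene benzannulations; new here is a 4-pyrone as migrating group and as central double bond, and its small aromatic stabilisation should make closure no harder than on carbocyclic scaffolds. The benzene ring of A closes by thermal disrotatory six-electron electrocyclisation (bond C6-C7) to cyclohexadienone 31, whose C6 methylene enolises to the C7 phenol and makes the sequence irreversible. No stereocentre is created. The step needs the 1,2-shift to outrun cyclopropanation of the alkene on C4a and needs the ketene to meet no nucleophile: metal-free irradiation avoids a carbenoid, light of 420-450 nm reaches only the diazoketone band and leaves both pyrone chromophores unexcited, and dry toluene at high dilution keeps water and the product phenol away from 30. Since the medium is neutral and non-oxidising, the dioxolane and the acidic bridge CH2 have nothing to react with.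

Step 19
Reactants: 32 7-hydroxy-2-[(2-isopropyl-8-methoxy-4-oxo-4H-chromen-5-yl)methyl]-5-[(2-methyl-1,3-dioxolan-2-yl)methyl]-4H-chromen-4-one
Product: 33 7-hydroxy-2-[(2-isopropyl-8-methoxy-4-oxo-4H-chromen-5-yl)methyl]-5-(2-oxopropyl)-4H-chromen-4-one (target)
Conditions: 1 M HCl, THF, rt
Reagents that add atoms: water O
Why: Acid-catalysed ketal hydrolysis releases the 2-oxopropyl group, and both chromones, the phenol and the methyl ether tolerate dilute acid.

Compound list
1 | kojic acid (5-hydroxy-2-(hydroxymethyl)-4H-pyran-4-one) | OCC1=CC(=O)C(O)=CO1 | starting material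
2 | formaldehyde | C=O | starting material
3 | 3-hydroxy-2,6-bis(hydroxymethyl)-4H-pyran-4-one | OCC1=CC(=O)C(O)=C(CO)O1 | intermediate
4 | 6-(hydroxymethyl)-2,2-dimethyl-4H-pyrano[3,2-d][1,3]dioxin-8-one | OCC1=CC(=O)C2=C(COC(C)(C)O2)O1 | intermediate
5 | 6-(chloromethyl)-2,2-dimethyl-4H-pyrano[3,2-d][1,3]dioxin-8-one | ClCC1=CC(=O)C2=C(COC(C)(C)O2)O1 | intermediate
6 | 2',6'-dihydroxyacetophenone | CC(=O)c1c(O)cccc1O | starting material
7 | isobutyryl chloride | CC(C)C(Cl)=O | starting material
8 | trilithium salt of 6 (bis-phenoxide enolate) | [Li+].[Li+].[Li+].C=C([O-])c1c([O-])cccc1[O-] | intermediate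
9 | 1-(2,6-dihydroxyphenyl)-4-methylpentane-1,3-dione | CC(C)C(=O)CC(=O)c1c(O)cccc1O | intermediate
10 | 5-hydroxy-2-isopropyl-4H-chromen-4-one | CC(C)c1cc(=O)c2c(O)cccc2o1 | intermediate
11 | potassium 5-hydroxy-2-isopropyl-4-oxo-4H-chromen-8-yl sulfate | CC(C)c1cc(=O)c2c(O)ccc(OS(=O)(=O)[O-])c2o1.[K+] | intermediate
12 | 5,8-dihydroxy-2-isopropyl-4H-chromen-4-one | CC(C)c1cc(=O)c2c(O)ccc(O)c2o1 | intermediate
13 | 5-hydroxy-2-isopropyl-8-methoxy-4H-chromen-4-one | COc1ccc(O)c2c(=O)cc(C(C)C)oc12 | intermediate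
14 | 2-isopropyl-8-methoxy-4-oxo-4H-chromen-5-yl trifluoromethanesulfonate | COc1ccc(OS(=O)(=O)C(F)(F)F)c2c(=O)cc(C(C)C)oc12 | intermediate
15 | 2-isopropyl-8-methoxy-5-(4,4,5,5-tetramethyl-1,3,2-dioxaborolan-2-yl)-4H-chromen-4-one | COc1ccc(B2OC(C)(C)C(C)(C)O2)c2c(=O)cc(C(C)C)oc12 | intermediate
16 | 6-[(2-isopropyl-8-methoxy-4-oxo-4H-chromen-5-yl)methyl]-2,2-dimethyl-4H-pyrano[3,2-d][1,3]dioxin-8-one | COc1ccc(CC2=CC(=O)C3=C(COC(C)(C)O3)O2)c2c(=O)cc(C(C)C)oc12 | intermediate
17 | 5-{[5-hydroxy-6-(hydroxymethyl)-4-oxo-4H-pyran-2-yl]methyl}-2-isopropyl-8-methoxy-4H-chromen-4-one | COc1ccc(CC2=CC(=O)C(O)=C(CO)O2)c2c(=O)cc(C(C)C)oc12 | intermediate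
18 | 2-(hydroxymethyl)-6-[(2-isopropyl-8-methoxy-4-oxo-4H-chromen-5-yl)methyl]-4-oxo-4H-pyran-3-yl trifluoromethanesulfonate | COc1ccc(CC2=CC(=O)C(OS(=O)(=O)C(F)(F)F)=C(CO)O2)c2c(=O)cc(C(C)C)oc12 | intermediate
19 | acetylacetone (pentane-2,4-dione) | CC(=O)CC(C)=O | starting material
20 | 1-(2-methyl-1,3-dioxolan-2-yl)propan-2-one | CC(=O)CC1(C)OCCO1 | intermediate
21 | lithium 3-(2-methyl-1,3-dioxolan-2-yl)prop-1-en-2-olate | [Li+].C=C([O-])CC1(C)OCCO1 | intermediate
22 | 3-(2-methyl-1,3-dioxolan-2-yl)prop-1-en-2-yl trifluoromethanesulfonate | C=C(CC1(C)OCCO1)OS(=O)(=O)C(F)(F)F | intermediate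
23 | 4,4,5,5-tetramethyl-2-[3-(2-methyl-1,3-dioxolan-2-yl)prop-1-en-2-yl]-1,3,2-dioxaborolane | C=C(CC1(C)OCCO1)B1OC(C)(C)C(C)(C)O1 | intermediate
24 | 5-({6-(hydroxymethyl)-5-[3-(2-methyl-1,3-dioxolan-2-yl)prop-1-en-2-yl]-4-oxo-4H-pyran-2-yl}methyl)-2-isopropyl-8-methoxy-4H-chromen-4-one | C=C(CC1(C)OCCO1)C1=C(CO)OC(Cc2ccc(OC)c3oc(C(C)C)cc(=O)c23)=CC1=O | intermediate
25 | 6-[(2-isopropyl-8-methoxy-4-oxo-4H-chromen-5-yl)methyl]-3-[3-(2-methyl-1,3-dioxolan-2-yl)prop-1-en-2-yl]-4-oxo-4H-pyran-2-carbaldehyde | C=C(CC1(C)OCCO1)C1=C(C=O)OC(Cc2ccc(OC)c3oc(C(C)C)cc(=O)c23)=CC1=O | intermediate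
26 | 6-[(2-isopropyl-8-methoxy-4-oxo-4H-chromen-5-yl)methyl]-3-[3-(2-methyl-1,3-dioxolan-2-yl)prop-1-en-2-yl]-4-oxo-4H-pyran-2-carboxylic acid | C=C(CC1(C)OCCO1)C1=C(C(=O)O)OC(Cc2ccc(OC)c3oc(C(C)C)cc(=O)c23)=CC1=O | intermediate
27 | (trimethylsilyl)diazomethane | C[Si](C)(C)C=[N+]=[N-] | starting material
28 | 6-[(2-isopropyl-8-methoxy-4-oxo-4H-chromen-5-yl)methyl]-3-[3-(2-methyl-1,3-dioxolan-2-yl)prop-1-en-2-yl]-4-oxo-4H-pyran-2-carbonyl chloride | C=C(CC1(C)OCCO1)C1=C(C(=O)Cl)OC(Cc2ccc(OC)c3oc(C(C)C)cc(=O)c23)=CC1=O | intermediate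
29 | 5-({6-(diazoacetyl)-5-[3-(2-methyl-1,3-dioxolan-2-yl)prop-1-en-2-yl]-4-oxo-4H-pyran-2-yl}methyl)-2-isopropyl-8-methoxy-4H-chromen-4-one | C=C(CC1(C)OCCO1)C1=C(C(=O)C=[N+]=[N-])OC(Cc2ccc(OC)c3oc(C(C)C)cc(=O)c23)=CC1=O | intermediate
30 | dienylketene: 5-({5-[3-(2-methyl-1,3-dioxolan-2-yl)prop-1-en-2-yl]-4-oxo-6-(2-oxoethenyl)-4H-pyran-2-yl}methyl)-2-isopropyl-8-methoxy-4H-chromen-4-one | C=C(CC1(C)OCCO1)C1=C(C=C=O)OC(Cc2ccc(OC)c3oc(C(C)C)cc(=O)c23)=CC1=O | intermediate
31 | cyclohexadienone (keto tautomer of 32): 2-[(2-isopropyl-8-methoxy-4-oxo-4H-chromen-5-yl)methyl]-5-[(2-methyl-1,3-dioxolan-2-yl)methyl]-6H-chromene-4,7-dione | O=C1CC(CC2(C)OCCO2)=C2C(=O)C=C(Cc3ccc(OC)c4oc(C(C)C)cc(=O)c34)OC2=C1 | intermediate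
32 | 7-hydroxy-2-[(2-isopropyl-8-methoxy-4-oxo-4H-chromen-5-yl)methyl]-5-[(2-methyl-1,3-dioxolan-2-yl)methyl]-4H-chromen-4-one | CC1(OCCO1)Cc1cc(O)cc2oc(Cc3ccc(OC)c4oc(C(C)C)cc(=O)c34)cc(=O)c12 | intermediate
33 | 7-hydroxy-2-[(2-isopropyl-8-methoxy-4-oxo-4H-chromen-5-yl)methyl]-5-(2-oxopropyl)-4H-chromen-4-one (CNP0592286.0) | COc1ccc(Cc2cc(=O)c3c(CC(C)=O)cc(O)cc3o2)c2c(=O)cc(C(C)C)oc12 | target

Total step count: 19
Longest linear sequence: 13 steps (steps 4-8, 9-11 and 15-19)

Steps most likely to fail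

1. Step 18.
- What may go wrong: nitrogen loss may be diverted before the ketene exists, by addition of the carbene or of the intact diazo dipole to the alkene on C4a. The pyrone chromophores may also degrade under irradiation.
- Fallback: it builds the benzene ring of A without a diazo compound and without light. It sets out from 24 and comes back at 32.
- PPh3 and NCS should convert 24 into the chloromethylpyrone F1.
- Palladium-catalysed methoxycarbonylation (PdCl2(PPh3)2, CO 1 atm, MeOH, K2CO3, THF, 50 °C), known for benzylic chlorides, should give the methyl pyronylacetate F2. In F2 the former hydroxymethyl carbon is C8 and the CO carbon is C7.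
- LiOH in THF/H2O at 0 °C should free the pyronylacetic acid F3.
- Warming F3 with Ac2O and NaOAc (80-100 °C) is the ring-closing stage of the Stobbe phenol and naphthol syntheses. It should dehydrate F3 through its mixed anhydride, close C6-C7 and trap the phenol as the aryl acetate F4.
- K2CO3 in MeOH then gives 32.

2. Step 15.
- What may go wrong: transmetalation at a palladium centre flanked by the C4 carbonyl and the CH2OH may be slow. Base-induced loss of the triflyl group (direct S-O cleavage or transfer to the neighbouring hydroxyl) and protodeboronation of 23 could then take over.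
- Fallback: it changes the transmetalating metal and removes base and water altogether. It sets out from 22 and 18 and comes back at 24.
- Bu3SnSnBu3, Pd(PPh3)4 and LiCl in THF at reflux should turn 22 into the alkenylstannane F5.
- A Stille coupling of F5 with 18 (Pd(PPh3)4, LiCl, CuI, DMF, 60 °C) should give 24.

3. Step 9.
- What may go wrong: the very electrophilic chloromethyl group may be solvolysed by the aqueous base or quaternise phosphine. The boronate 15, which lies peri to a carbonyl group, may also protodeboronate before coupling.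
- Fallback: it forms the bridge bond by carbonyl addition and then removes the oxygen. It sets out from 4 and 14 and comes back at 17.
- MnO2 in CH2Cl2 should oxidise 4 to the pyrone aldehyde F6.
- Nozaki-Hiyama-Kishi coupling of 14 with F6 (CrCl2, NiCl2 cat., DMF, rt), which spares enones, should give the racemic carbinol F7.
- 1 M HCl in THF should remove the acetonide to give the triol F8.
- Ionic hydrogenation (Et3SiH, CF3CO2H, CH2Cl2, 0 °C) is assisted by the methoxy group para to the bridge carbon. It should remove only the doubly activated hydroxyl, erase the stereocentre and give 17.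

Further compounds
F1 | step 18 | 5-({6-(chloromethyl)-5-[3-(2-methyl-1,3-dioxolan-2-yl)prop-1-en-2-yl]-4-oxo-4H-pyran-2-yl}methyl)-2-isopropyl-8-methoxy-4H-chromen-4-one | C=C(CC1(C)OCCO1)C1=C(CCl)OC(Cc2ccc(OC)c3oc(C(C)C)cc(=O)c23)=CC1=O
F2 | step 18 | methyl 2-{6-[(2-isopropyl-8-methoxy-4-oxo-4H-chromen-5-yl)methyl]-3-[3-(2-methyl-1,3-dioxolan-2-yl)prop-1-en-2-yl]-4-oxo-4H-pyran-2-yl}acetate | C=C(CC1(C)OCCO1)C1=C(CC(=O)OC)OC(Cc2ccc(OC)c3oc(C(C)C)cc(=O)c23)=CC1=O
F3 | step 18 | 2-{6-[(2-isopropyl-8-methoxy-4-oxo-4H-chromen-5-yl)methyl]-3-[3-(2-methyl-1,3-dioxolan-2-yl)prop-1-en-2-yl]-4-oxo-4H-pyran-2-yl}acetic acid | C=C(CC1(C)OCCO1)C1=C(CC(=O)O)OC(Cc2ccc(OC)c3oc(C(C)C)cc(=O)c23)=CC1=O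
F4 | step 18 | 2-[(2-isopropyl-8-methoxy-4-oxo-4H-chromen-5-yl)methyl]-5-[(2-methyl-1,3-dioxolan-2-yl)methyl]-4-oxo-4H-chromen-7-yl acetate | CC(=O)Oc1cc(CC2(C)OCCO2)c2c(=O)cc(Cc3ccc(OC)c4oc(C(C)C)cc(=O)c34)oc2c1
F5 | step 15 | tributyl[3-(2-methyl-1,3-dioxolan-2-yl)prop-1-en-2-yl]stannane | C=C(CC1(C)OCCO1)[Sn](CCCC)(CCCC)CCCC
F6 | step 9 | 2,2-dimethyl-8-oxo-4H-pyrano[3,2-d][1,3]dioxine-6-carbaldehyde | O=CC1=CC(=O)C2=C(COC(C)(C)O2)O1
F7 | step 9 | 6-[hydroxy(2-isopropyl-8-methoxy-4-oxo-4H-chromen-5-yl)methyl]-2,2-dimethyl-4H-pyrano[3,2-d][1,3]dioxin-8-one (racemic) | COc1ccc(C(O)C2=CC(=O)C3=C(COC(C)(C)O3)O2)c2c(=O)cc(C(C)C)oc12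
F8 | step 9 | 5-{hydroxy[5-hydroxy-6-(hydroxymethyl)-4-oxo-4H-pyran-2-yl]methyl}-2-isopropyl-8-methoxy-4H-chromen-4-one (racemic) | COc1ccc(C(O)C2=CC(=O)C(O)=C(CO)O2)c2c(=O)cc(C(C)C)oc12
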